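A direct plan would O-alkylate the phenol of ring B (4-allyl-2,6-dimethoxyphenyl) with the ring A bromo ketone A1 (ring A: 3,4-dimethoxyphenyl) to the aryloxy ketone A2, would set C8 (the aryloxy carbon; C7 benzylic, C9 methyl) by enantioselective phase-transfer methylation of its enolate (A3), would reduce the ketone under chelation control to the erythro carbinol A4 and would acetylate it. Its weakest step would be the enolate methylation: it would have no close precedent on a carbon bearing an aryloxy group, and A3 would stay enolisable under the same base, so racemisation and double methylation would compete. The ketone reduction would inherit any loss of configuration at C8 as a lower enantiomer ratio. The ether formation on A1 would add a step that only postpones the C9 methyl group.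

The new route disconnects the bond from C7 to ring A and the acetate C–O bond at C7. In one flask the ring A aryltitanium, the aldehyde that carries C8, C9 and ring B, and acetic anhydride would be joined. The step exploits the aryloxy group on C8: as the polar, non-chelating substituent of a Felkin–Anh transition state it steers the aryl group so that the C7 oxygen ends anti to the C8 oxygen, the erythro pattern of the target. C8 itself would come from methyl (R)-lactate by Mitsunobu inversion with the ring B phenol, so neither an enolate methylation nor a ketone reduction is needed.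

Key step: step 3

Assumption: the Grignard reagent of ring A is taken as its commercial THF solution; it could equally be made from 4-bromo-1,2-dimethoxybenzene and magnesium.

Step 1
Reactants: 1 4-allyl-2,6-dimethoxyphenol (methoxyeugenol); 2 methyl (R)-lactate
Product: 3 methyl (S)-2-(4-allyl-2,6-dimethoxyphenoxy)propanoate
Conditions: PPh3 (1.3 equiv), DIAD (1.3 equiv), THF, 0 °C → rt
Reagents that add atoms: none
Why: Mitsunobu etherification, in which the lactate hydroxyl, activated as its alkoxyphosphonium ion next to the ester carbonyl, is displaced by the phenoxide of 1 in an SN2 reaction, so that C8 should be set as S by inversion of the R centre of 2 under neutral conditions that leave the allyl group and the aryl methyl ethers untouched.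

Step 2
Reactants: 3 methyl (S)-2-(4-allyl-2,6-dimethoxyphenoxy)propanoate
Product: 4 (S)-2-(4-allyl-2,6-dimethoxyphenoxy)propanal
Conditions: iBu2AlH (1.1 equiv), CH2Cl2, −78 °C; MeOH, then aqueous potassium sodium tartrate, −78 °C → rt; crude 4 used at once without chromatography
Reagents that add atoms: none
Why: Partial reduction of an ester by iBu2AlH, in which the tetrahedral aluminium hemiacetal should survive at −78 °C until the cold quench, so that the aldehyde is released only on neutral work-up, no new stereocentre is formed and the acidic C8–H is never exposed to base.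

Step 3
Reactants: 4 (S)-2-(4-allyl-2,6-dimethoxyphenoxy)propanal; 5 (3,4-dimethoxyphenyl)magnesium bromide
Product: 8 Maceneolignan H [(1R,2S)-2-(4-allyl-2,6-dimethoxyphenoxy)-1-(3,4-dimethoxyphenyl)propyl acetate], via (3,4-dimethoxyphenyl)titanium triisopropoxide 6 (not isolated), via titanium alkoxide of the erythro carbinol 7 (not isolated)
Conditions: 5 (1.5 equiv), ClTi(OiPr)3 (1.6 equiv), THF, −78 → 0 °C; 4, THF, −78 → −10 °C; then pyridine (10 equiv), Ac2O (8 equiv), DMAP (0.2 equiv), −10 °C → rt; aqueous NaHCO3
Reagents that add atoms: acetic anhydride, CC(=O)OC(C)=O; chlorotitanium triisopropoxide, CC(C)O[Ti](Cl)(OC(C)C)OC(C)C (its atoms stay only in 6 and 7)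
Why: The Grignard reagent 5 is transmetalated by ClTi(OiPr)3 to the aryltitanium triisopropoxide 6, which is only weakly basic and weakly Lewis acidic and adds to the aldehyde carbonyl of 4 through a four-centre transition state; the titanium alkoxide 7 is then O-acetylated in the same flask by DMAP-catalysed acyl transfer from Ac2O, which does not touch the C7–O bond. The closest known reaction type is the non-chelation-controlled 1,2-addition of organotitanium triisopropoxides to α-alkoxy aldehydes, followed by acylation of the metal alkoxide. The new stereocentre C7 is controlled by C8 through a polar Felkin–Anh transition state: the C8–OAr bond lies anti to the incoming aryl group, which passes the C8–H and attacks the Re face of the S aldehyde, so C7 should form as R with its oxygen anti to the C8 oxygen (erythro). The step needs facial selectivity without chelation and no epimerisation at C8; the first is secured by the three isopropoxide ligands, which leave tetravalent titanium too weak a Lewis acid to bridge the carbonyl oxygen and the hindered, poorly basic 2,6-dimethoxyphenoxy oxygen, and the second by the low basicity of 6, which should not enolise 4 at low temperature. It also needs chemoselectivity, which follows from the inertness of 6 towards the allyl group and the aryl methyl ethers, while pyridine buffers the acetylation so that the electron-rich benzylic C7–O bond should not ionise.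

Compound list
1 | 4-allyl-2,6-dimethoxyphenol (methoxyeugenol) | C=CCc1cc(OC)c(O)c(OC)c1 | starting material
2 | methyl (R)-lactate, methyl (2R)-2-hydroxypropanoate | C[C@@H](O)C(=O)OC | starting material
3 | methyl (S)-2-(4-allyl-2,6-dimethoxyphenoxy)propanoate | C=CCc1cc(OC)c(O[C@@H](C)C(=O)OC)c(OC)c1 | intermediate
4 | (S)-2-(4-allyl-2,6-dimethoxyphenoxy)propanal | C=CCc1cc(OC)c(O[C@@H](C)C=O)c(OC)c1 | intermediate
5 | (3,4-dimethoxyphenyl)magnesium bromide | COc1ccc([Mg]Br)cc1OC | starting material
6 | (3,4-dimethoxyphenyl)titanium triisopropoxide | COc1ccc([Ti](OC(C)C)(OC(C)C)OC(C)C)cc1OC | intermediate (not isolated)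
7 | triisopropoxytitanium alkoxide of (1R,2S)-2-(4-allyl-2,6-dimethoxyphenoxy)-1-(3,4-dimethoxyphenyl)propan-1-ol | C=CCc1cc(OC)c(O[C@@H](C)[C@H](O[Ti](OC(C)C)(OC(C)C)OC(C)C)c2ccc(OC)c(OC)c2)c(OC)c1 | intermediate (not isolated)
8 | Maceneolignan H, (1R,2S)-2-(4-allyl-2,6-dimethoxyphenoxy)-1-(3,4-dimethoxyphenyl)propyl acetate | C=CCc1cc(OC)c(O[C@@H](C)[C@H](OC(C)=O)c2ccc(OC)c(OC)c2)c(OC)c1 | target

Total step count: 3. Longest linear sequence: 3 steps (1 → 3 → 4 → 8).

Steps most likely to fail

Step 3: the aryl addition may show poor facial selectivity (partial chelation would lead to the threo isomer), or the acylation in the flask may stay incomplete. The fallback sets out from aldehyde 4. The Grignard reagent 5 would be added directly in THF at −78 °C and quenched with NH4Cl, with no need for selectivity, to give (2S)-2-(4-allyl-2,6-dimethoxyphenoxy)-1-(3,4-dimethoxyphenyl)propan-1-ol F1 as a mixture of C7 epimers. Oxidation with Dess–Martin periodinane buffered by NaHCO3 would give (S)-2-(4-allyl-2,6-dimethoxyphenoxy)-1-(3,4-dimethoxyphenyl)propan-1-one F2. Chelation-controlled reduction with Zn(BH4)2 in Et2O at −30 °C would give (1R,2S)-2-(4-allyl-2,6-dimethoxyphenoxy)-1-(3,4-dimethoxyphenyl)propan-1-ol F3. Acetylation with Ac2O, pyridine and DMAP would come back to the route at 8.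

Step 2: the partial reduction may run on to the primary alcohol, or the aldehyde may lose configuration at C8 during work-up. The fallback sets out from ester 3. Full reduction with LiAlH4 in THF at 0 °C would give (S)-2-(4-allyl-2,6-dimethoxyphenoxy)propan-1-ol F4. Oxidation with Dess–Martin periodinane and NaHCO3 in CH2Cl2 at 0 °C, followed by filtration and direct use, would come back to the route at 4.

Step 1: the Mitsunobu coupling of the hindered phenol may be slow, so that alkylation of the reduced azodicarboxylate or elimination to methyl acrylate would compete. The fallback sets out from lactate 2. Tf2O and 2,6-lutidine in CH2Cl2 at −78 °C would give methyl (R)-2-(trifluoromethylsulfonyloxy)propanoate F5. The potassium phenoxide of 1 (K2CO3, MeCN, −20 → 0 °C) would displace the triflate by SN2 with inversion and come back to the route at 3.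

Further compounds
F1 | step 3 | (2S)-2-(4-allyl-2,6-dimethoxyphenoxy)-1-(3,4-dimethoxyphenyl)propan-1-ol, mixture of C7 epimers | C=CCc1cc(OC)c(O[C@@H](C)C(O)c2ccc(OC)c(OC)c2)c(OC)c1
F2 | step 3 | (S)-2-(4-allyl-2,6-dimethoxyphenoxy)-1-(3,4-dimethoxyphenyl)propan-1-one | C=CCc1cc(OC)c(O[C@@H](C)C(=O)c2ccc(OC)c(OC)c2)c(OC)c1
F3 | step 3 | (1R,2S)-2-(4-allyl-2,6-dimethoxyphenoxy)-1-(3,4-dimethoxyphenyl)propan-1-ol | C=CCc1cc(OC)c(O[C@@H](C)[C@H](O)c2ccc(OC)c(OC)c2)c(OC)c1
F4 | step 2 | (S)-2-(4-allyl-2,6-dimethoxyphenoxy)propan-1-ol | C=CCc1cc(OC)c(O[C@@H](C)CO)c(OC)c1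
F5 | step 1 | methyl (R)-2-(trifluoromethylsulfonyloxy)propanoate | C[C@@H](OS(=O)(=O)C(F)(F)F)C(=O)OC
A1 | direct plan | 2-bromo-1-(3,4-dimethoxyphenyl)ethan-1-one | COc1ccc(C(=O)CBr)cc1OC
A2 | direct plan | 2-(4-allyl-2,6-dimethoxyphenoxy)-1-(3,4-dimethoxyphenyl)ethan-1-one | C=CCc1cc(OC)c(OCC(=O)c2ccc(OC)c(OC)c2)c(OC)c1
A3 | direct plan | (S)-2-(4-allyl-2,6-dimethoxyphenoxy)-1-(3,4-dimethoxyphenyl)propan-1-one | C=CCc1cc(OC)c(O[C@@H](C)C(=O)c2ccc(OC)c(OC)c2)c(OC)c1
A4 | direct plan | (1R,2S)-2-(4-allyl-2,6-dimethoxyphenoxy)-1-(3,4-dimethoxyphenyl)propan-1-ol | C=CCc1cc(OC)c(O[C@@H](C)[C@H](O)c2ccc(OC)c(OC)c2)c(OC)c1
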